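Time is a poor clock for this flask, so I reckon in another.

the same everywhere: substrate 1.6 M
- Friday's: coupling partner 0.60 equiv; initiator 2.5 mol%; run made earlier
- Thursday's: coupling partner 0.90 equiv; initiator 2.5 mol%; run made earlier
- Sunday's: coupling partner 1.2 equiv; initiator 1.2 mol%; run made earlier
- flask: coupling partner 1.20 equiv; initiator 2.5 mol%; time 25 min

- Friday's (time / min: product / %, ended carrier / %, substrate / %): 2.50: 10.3, 0.6, 89.6; 4.00: 15.7, 0.3, 83.5; 6.00: 21.0, 0.8, 78.0; 10.0: 29.4, 1.4, 70.4; 20.0: 38.4, 2.8, 57.1; 30.0: 43.1, 2.8, 52.6
- Thursday's (time / min: product / %, ended carrier / %, substrate / %): 2.00: 13.5, 0.1, 86.5; 6.00: 30.7, 0.5, 68.1; 10.0: 40.7, 1.3, 57.3; 15.0: 49.4, 2.2, 47.2; 25.0: 59.0, 2.5, 37.7; 30.0: 61.4, 2.9, 35.0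
- Sunday's (time / min: product / %, ended carrier / %, substrate / %): 6.00: 24.8, 0.6, 74.2; 12.0: 40.0, 0.7, 60.5; 20.0: 49.6, 1.8, 48.8; 25.0: 54.3, 1.3, 43.8; 30.0: 57.0, 0.5, 41.5

(scatter of a reading: 0.5 percentage points)

- a species is counted by the substrate in it: one ended chains counts as two
- steps under discussion: initiator -> 2 initiating radical; substrate + initiating radical -> capped initiator + first chain carrier; coupling partner + first chain carrier <-> product + second chain carrier; substrate + second chain carrier -> by-product + first chain carrier; first chain carrier -> ended carrier; 2 first chain carrier -> ended chains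

* how much product the flask holds at 25 min, in percent of the substrate charged
* how much ended carrier the flask holds at 25 min, in percent of the substrate charged

I write the rate as k·c(substrate)·c(coupling partner), with k free to change in time. With x the product as a fraction of the substrate charged and E the equivalents of partner, integration gives the exposure, ln[(E − x)/(E(1 − x))]/(E − 1). Sunday's run has the flask's E, and its reading of 54.3% at 25.0 min gives an exposure of 0.903. That makes 75.3 as the exposure per equivalent of initiator. Thursday's exposure at 25.0 min, 1.74, is about twice Sunday's, so I take exposure as proportional to initiator.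

Sunday's exposure at 6.00 min is 0.268, so my curve for the flask starts at a slope of 0.111 min⁻¹. Product reaches 0.5 of the charge at an exposure of 0.771. On Sunday's scale that is 0.370, which lies above 0.268 and below Sunday's 0.527 at 12.0 min. So the crossing comes between 6.00 min and 12.0 min. At 25 min the exposure is 1.88, which gives 73.3%. The slope there is down to 0.00753 min⁻¹, and substrate, the limiting reagent, gives my curve its ceiling at the full charge.

The forecast is lower than my figure, at 71.5% (68% to 75%) of product and 2.6% (1.9% to 3.3%) of ended carrier, and it reads: “Ended carrier tracks initiator and barely depends on partner”.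

The flask gives 73.5% of product and 2.62% of ended carrier.

    initiator → 2 initiating radical (k = 7.40 × 10⁻⁴ s⁻¹)
    substrate + initiating radical → capped initiator + first chain carrier (k = 1.40 × 10⁵ M⁻¹ s⁻¹)
    coupling partner + first chain carrier ⇌ product + second chain carrier (K = 1.60, k = 15000 M⁻¹ s⁻¹)
    substrate + second chain carrier → by-product + first chain carrier (k = 23000 M⁻¹ s⁻¹)
    first chain carrier → ended carrier (k = 460 s⁻¹)
    2 first chain carrier → ended chains (k = 1.00 × 10⁹ M⁻¹ s⁻¹)

That product is 76.1 of exposure per equivalent of initiator, against my 75.3. At 5.38 min the flask's first chain carrier goes forward to product 43 times as fast as it goes to ended carrier, counting the forward rate of that reversible step alone. With 1.5 mol% of initiator, 75.3 gives an exposure of 1.13 and so 60.3% of product; that flask gives 60.6%.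

(The runs stem from a simulated flask for substances that don't exist; the scatter is artificial.)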